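**The question.** How much target stands in this flask at the asked time, and has it stopped?

- delta: starting material 0.0020 M; coupling partner 0.80 equiv (fed, over 50 s); run made earlier; the fed solution adds 0.25 times the starting volume
- flask: starting material 0.0010 M; coupling partner 0.800 equiv (fed, over 50 s); time 4.0 min; the fed solution adds 0.25 times the starting volume
- delta (time / s: target / %, starting material / %): 10.0: 9.8, 90.8; 15.0: 14.6, 84.5; 25.0: 27.1, 75.8

(each reading ± 1 percentage point)
- amounts are per litre of the starting volume; all of the dose is in the solution fed
- the earlier runs were read with a standard deviation of 1 percentage point
- a reading or a percentage of target counts all its forms, free or not
- the reaction counts as stopped when no species that holds the starting material changes by six tenths of a point or more over the second half of the time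
* why nothing more happens at 4.0 min, or that something still does (it is still moving / the coupling partner has run out first / all of the starting material has reacted)
* target at 4.0 min, in percent of the starting material charged

**Upper bound.** You have 0.800 equiv of coupling partner, the limiting reagent, so target cannot pass 80.0%.

**Tighter bracket.** At the last delta reading, 40.0% had been fed and 27.1% stood as target. I count the lag as loss, which these readings cannot prove. Capture odds, target made per unit of fed partner not in target, are then 2.10. Even odds, a ratio of one and the neutral point of this scale, would give half the ceiling.

A loss second order in partner keeps the odds when the same equivalents go into a weaker solution, giving 54.2%. A first-order loss scales them with concentration, here half, to 1.05, giving 41.0%.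

**Stopping.** As a rough time constant from the delta readings, I divide the last lag by the last rise of target per second, which gives 10.3 s. Doubled for this flask, that estimate is 20.6 s, so by my reckoning the tail after feeding shrinks the unreacted partner to 0.0100% of its amount, and I expect a stop.

**Result.** The forecast said 76% and it is still moving, since “this looks like clean 1:1 coupling”, which sits near the all-partner figure and above my bracket. The flask gives 46.3%: the coupling partner has run out first, with 0% of the partner left.

    starting material + coupling partner → target (k = 144 M⁻¹ s⁻¹)
    2 coupling partner → side product (k = 331 M⁻¹ s⁻¹)
    coupling partner → decomposed reagent (k = 0.0221 s⁻¹)
    crystals ⇌ target, rate k4*(cs4 - [target]) while solid is left; crystals form when [target] > cs4 (solubility = 0.470 mM, k = 9.33 s⁻¹)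

Its odds are 1.37, or 0.652 of the delta value.

**Second flask.** With 6.0 × 10⁻⁴ M of starting material, the same two scalings from 1.37 give odds of 0.824 to 1.37, so 36.1% to 46.2% target. That flask gives 40.3%.

Readings and results are simulated on assumed constants, and the scatter is random.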